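**Assumption:** atoms carry ent-kaurane numbers (C1–C20; C6 and C7 are the two lactone carbonyl carbons). In step 1 the antipode of the chiral amine that gives the R adduct is used. Nothing here has been run; stereochemical outcomes are predictions.

## Retrosynthetic overview

1. Guidongnin C ⇐ exo-face hydrogenation of its 16-methylidene analogue ⇐ α-methylenation and C11 reduction of a bridged diketone.
2. Ring D (C16–C13) by intramolecular Michael addition of a C8 acetyl group to a ring C enone; ring C (C9–C11, C8–C14) by acyl-radical conjugate addition then enolate alkylation on a 3-acetyl-5,6-dihydropyranone (new step).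
3. δ-Lactone and quaternary C10 (C9–C10) by Cp2TiCl-mediated opening of a spiro-epoxide and Giese addition to an acrylate.
4. Ring A γ-lactone from (R)-3-methyl-3-(nitromethyl)cyclohexanone by Nef reaction, reduction and intramolecular Claisen acylation; C4 from an organocatalytic nitro-Michael addition.
5. Ring order: ring A (purchased) → γ-lactone → δ-lactone → ring C → ring D.

## Route

Step 1
Reactants: 1 3-methylcyclohex-2-en-1-one; 2 nitromethane
Product: 3 (R)-3-methyl-3-(nitromethyl)cyclohexan-1-one
Conditions: chiral primary–tertiary 1,2-diamine derived from tert-leucine (10 mol%), PhCO2H (10 mol%), MeNO2 (neat), 30 °C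
Reagents that add atoms: nitromethane, C[N+](=O)[O-]
Why: Primary-amine iminium catalysis (asymmetric nitro-Michael addition to a β,β-disubstituted enone) delivers the nitronate to one face of the iminium ion and sets the quaternary C4 as R, the stereocentre from which all later ones are relayed.

Step 2
Reactants: 3 (R)-3-methyl-3-(nitromethyl)cyclohexan-1-one; 4 ozone
Product: 6 (R)-3-(hydroxymethyl)-3-methylcyclohexan-1-one, via keto aldehyde 5 (not isolated)
Conditions: NaOMe (1.05 equiv), MeOH, 0 °C; O3, CH2Cl2/MeOH, −78 °C; then NaBH4, −78 °C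
Reagents that add atoms: ozone, [O-][O+]=O
Why: Ozonolysis of the sodium nitronate (Nef-type reaction) gives the non-enolisable aldehyde, which NaBH4 reduces at −78 °C much faster than the ring ketone; C4 is untouched.

Step 3
Reactants: 6 (R)-3-(hydroxymethyl)-3-methylcyclohexan-1-one; 7 1,1'-carbonyldiimidazole
Product: 9 keto lactone (3aR,7aR)-3a-methyl-3a,4,5,6-tetrahydro-2-benzofuran-1,7(3H,7aH)-dione, via imidazolyl carbamate 8 (not isolated)
Conditions: CDI, CH2Cl2, rt; then NaH (2.2 equiv), THF, 0 °C → rt; aq. NH4Cl
Reagents that add atoms: 1,1'-carbonyldiimidazole, O=C(n1ccnc1)n1ccnc1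
Why: O-acylation then intramolecular Claisen (Dieckmann-type) acylation: only the C5 enolate can reach the carbamate (5-exo-trig), so C6 is attached at C5, and the epimerisable C5 settles as the cis-fused β-keto γ-lactone.

Step 4
Reactants: 9 keto lactone; 10 dibromomethane
Product: 11 methylene lactone (3aR,7aS)-3a-methyl-7-methylidenehexahydro-2-benzofuran-1(3H)-one
Conditions: Zn dust, CH2Br2, TiCl4, THF/CH2Cl2, 0 °C → rt
Reagents that add atoms: dibromomethane, BrCBr
Why: Lombardo–Takai methylenation with a non-basic reagent converts the ketone into the exocyclic C10=C20 alkene without attacking the lactone or epimerising C5.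

Step 5
Reactants: 11 methylene lactone; 12 3-chloroperbenzoic acid
Product: 13 spiro-epoxide of 11 (oxirane on C10=C20; oxygen on the face opposite C6)
Conditions: mCPBA, NaHCO3, CH2Cl2, 0 °C
Reagents that add atoms: 3-chloroperbenzoic acid, OOC(=O)c1cccc(Cl)c1
Why: Prilezhaev epoxidation of the electron-rich 1,1-disubstituted alkene on the convex face; the C10 configuration of the epoxide is erased in step 6, so a mixture is harmless.

Step 6
Reactants: 13 spiro-epoxide; 14 2,2,2-trifluoroethyl acrylate
Product: 16 spirolactone (C7,20 δ-lactone spiro-fused to ring A at C10; C20 cis to C19), via hydroxy ester 15 (not isolated)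
Conditions: Cp2TiCl2 (20 mol%), Mn powder, 2,4,6-trimethylpyridine hydrochloride, THF, rt; acrylate 14 (5 equiv)
Reagents that add atoms: 2,2,2-trifluoroethyl acrylate, C=CC(=O)OCC(F)(F)F
Why: Nugent–RajanBabu epoxide opening by Cp2TiCl (trivalent titanium, regenerated by Mn) gives the tertiary C10 radical carrying C20–O; its Giese addition to the acrylate occurs opposite C6 and the axial C19, and the alkoxide then lactonises on the activated ester, fixing C10 with C20 cis to C19.

Step 7
Reactants: 16 spirolactone; 17 N-acetylimidazole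
Product: 20 unsaturated keto lactone (3-acetyl-5,6-dihydro-2H-pyran-2-one spiro-fused at C10), via acetyl lactone 18 (not isolated), via selenide 19 (not isolated)
Conditions: LiN(SiMe3)2 (2.2 equiv), THF, −78 °C; N-acetylimidazole; then PhSeCl, −78 → 0 °C; then 30% H2O2, pyridine, CH2Cl2, 0 °C
Reagents that add atoms: N-acetylimidazole, CC(=O)n1ccnc1
Why: Crossed Claisen acylation at C8 (C5–H is shielded by two quaternary carbons), selenenylation of the β-keto lactone enolate and selenoxide syn-elimination towards C9 (the only β-hydrogens) give the doubly activated C8=C9 alkene; no stereocentre is formed.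

Step 8
Reactants: 20 unsaturated keto lactone; 21 4-chlorobutanal
Product: 23 cyclohexanone (ring C closed; C8 acetyl cis to H-9; C11 ketone), via chloro diketone 22 (not isolated)
Conditions: (n-Bu4N)4[W10O32] (2 mol%), 4-chlorobutanal (3 equiv), MeCN, 390 nm, rt; then K2CO3, NaI (cat.), 50 °C
Reagents that add atoms: 4-chlorobutanal, O=CCCCCl
Why: Proposed new method: photoexcited decatungstate abstracts the aldehyde hydrogen to give a nucleophilic acyl radical that adds to the neopentyl C9 of the alkylidene β-keto lactone on the face syn to C1 and anti to the branched C5 (sets C9), back hydrogen transfer gives 22, and K2CO3/NaI then closes ring C by 6-exo-tet C-alkylation of the β-keto lactone enolate on the face that carries the new chain (sets C8, acetyl cis to H-9); the closest known reaction types are decatungstate hydroacylation of simple electron-poor alkenes and Michael-initiated ring closure, neither shown on a spiro 3-acyl-dihydropyranone.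

Step 9
Reactants: 23 cyclohexanone
Product: 24 enone (C12=C13)
Conditions: Pd(OCOCF3)2 (5 mol%), DMSO (10 mol%), O2 (1 atm), AcOH, 80 °C
Reagents that add atoms: none
Why: Aerobic α,β-dehydrogenation by divalent palladium; C12–C13 is the only site with β-hydrogens (C8 and C10 are quaternary, the acetyl group has none), so only this enone can form and it cannot aromatise.

Step 10
Reactants: 24 enone
Product: 25 bridged diketone (bicyclo[3.2.1]octane closed; C16 is CH2)
Conditions: KN(SiMe3)2 (1.05 equiv), THF, −78 → 0 °C; AcOH
Reagents that add atoms: none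
Why: Kinetic deprotonation of the methyl ketone and intramolecular 5-exo-trig Michael addition of C16 to C13 close ring D; the acetyl group can reach C13 only from the face it occupies, which fixes C13, and any aldol adduct at C11 reverts.

Step 11
Reactants: 25 bridged diketone
Product: 26 11-alcohol (OH equatorial; trans to H-9)
Conditions: NaBH4, MeOH/CH2Cl2, −40 °C
Reagents that add atoms: none
Why: The cyclohexanone C11 is reduced faster than the cyclopentanone C15 (flanked by quaternary C8); hydride is expected on the endo face, opposite the axial C10 and ring A, giving the equatorial and thermodynamically preferred alcohol.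

Step 12
Reactants: 26 11-alcohol; 27 formaldehyde (as paraformaldehyde)
Product: 28 16-methylidene analogue of the target
Conditions: (CH2O)n, N-methylanilinium trifluoroacetate, THF, 65 °C
Reagents that add atoms: formaldehyde, C=O
Why: Mannich-type α-methylenation (Gras conditions) at C16, the only enolisable position of the C15 ketone.

Step 13
Reactants: 28 16-methylidene analogue
Product: 29 guidongnin C
Conditions: H2 (1 atm), Pd/C (10 wt%), EtOAc, rt
Reagents that add atoms: none
Why: Heterogeneous hydrogenation of the exocyclic enone from the exo face (the side of the one-carbon bridge C14) places H-16 exo and the methyl group endo, as in the target.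

## Compound list

1 | 3-methylcyclohex-2-en-1-one | CC1=CC(=O)CCC1 | starting material
2 | nitromethane | C[N+](=O)[O-] | starting material
3 | (R)-3-methyl-3-(nitromethyl)cyclohexan-1-one | O=C1CCC[C@@](C)(C[N+](=O)[O-])C1 | intermediate
4 | ozone | [O-][O+]=O | starting material
5 | (R)-1-methyl-3-oxocyclohexane-1-carbaldehyde (keto aldehyde) | O=C1CCC[C@@](C)(C=O)C1 | intermediate
6 | (R)-3-(hydroxymethyl)-3-methylcyclohexan-1-one | O=C1CCC[C@@](C)(CO)C1 | intermediate
7 | 1,1'-carbonyldiimidazole | O=C(n1ccnc1)n1ccnc1 | starting material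
8 | (R)-(1-methyl-3-oxocyclohexyl)methyl imidazole-1-carboxylate (imidazolyl carbamate) | O=C1CCC[C@@](C)(COC(=O)n2ccnc2)C1 | intermediate
9 | keto lactone (3aR,7aR)-3a-methyl-3a,4,5,6-tetrahydro-2-benzofuran-1,7(3H,7aH)-dione; cis-fused | O=C1CCC[C@@]2(C)COC(=O)[C@H]21 | intermediate
10 | dibromomethane | BrCBr | starting material
11 | methylene lactone (3aR,7aS)-3a-methyl-7-methylidenehexahydro-2-benzofuran-1(3H)-one; cis-fused | C=C1CCC[C@@]2(C)COC(=O)[C@H]21 | intermediate
12 | 3-chloroperbenzoic acid | OOC(=O)c1cccc(Cl)c1 | starting material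
13 | spiro-epoxide of 11 (oxirane C10–C20; O opposite C6) | O1[C@@]2(CCC[C@@]3(C)COC(=O)[C@H]32)C1 | intermediate
14 | 2,2,2-trifluoroethyl acrylate | C=CC(=O)OCC(F)(F)F | starting material
15 | hydroxy ester: 2,2,2-trifluoroethyl 3-[C10] propanoate of the ring A lactone; C10 bears CH2OH (C20, cis to C19) | OC[C@@]1(CCC(=O)OCC(F)(F)F)CCC[C@@]2(C)COC(=O)[C@H]21 | intermediate
16 | spirolactone: tetrahydropyran-2-one (C7, C8, C9, C10, C20, O) spiro at C10 to the ring A γ-lactone; C20 cis to C19 | O=C1CC[C@@]2(CCC[C@@]3(C)COC(=O)[C@H]32)CO1 | intermediate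
17 | N-acetylimidazole | CC(=O)n1ccnc1 | starting material
18 | 8-acetyl spirolactone (C8 epimers and enol) | CC(=O)C1C[C@@]2(CCC[C@@]3(C)COC(=O)[C@H]32)COC1=O | intermediate
19 | 8-acetyl-8-(phenylselanyl) spirolactone (C8 epimers) | CC(=O)C1([Se]c2ccccc2)C[C@@]2(CCC[C@@]3(C)COC(=O)[C@H]32)COC1=O | intermediate
20 | unsaturated keto lactone: 3-acetyl-5,6-dihydro-2H-pyran-2-one (C8=C9) spiro at C10 | CC(=O)C1=C[C@@]2(CCC[C@@]3(C)COC(=O)[C@H]32)COC1=O | intermediate
21 | 4-chlorobutanal | O=CCCCCl | starting material
22 | chloro diketone: 9-(4-chlorobutanoyl)-8-acetyl spirolactone; acyl group on C9 anti to C5; C8 epimers | ClCCCC(=O)[C@@H]1C(C(C)=O)C(=O)OC[C@]12CCC[C@@]3(C)COC(=O)[C@H]32 | intermediate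
23 | cyclohexanone: ring C (C8, C9, C11, C12, C13, C14) cis-fused to the δ-lactone; C11 ketone; C8 acetyl cis to H-9 | CC(=O)[C@]12CCCC(=O)[C@H]1[C@@]1(CCC[C@@]3(C)COC(=O)[C@H]31)COC2=O | intermediate
24 | enone: 23 with C12=C13 | CC(=O)[C@]12CC=CC(=O)[C@H]1[C@@]1(CCC[C@@]3(C)COC(=O)[C@H]31)COC2=O | intermediate
25 | bridged diketone: 11,15-dioxo bicyclo[3.2.1]octane core (C16–C13 bond formed; C16 is CH2) | C1C(=O)[C@]23C[C@H]1CC(=O)[C@H]2[C@@]1(CCC[C@@]2(C)COC(=O)[C@H]21)COC3=O | intermediate
26 | 11-alcohol: 25 with C11–OH equatorial (trans to H-9) | C1C(=O)[C@]23C[C@H]1C[C@@H](O)[C@H]2[C@@]1(CCC[C@@]2(C)COC(=O)[C@H]21)COC3=O | intermediate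
27 | formaldehyde (used as paraformaldehyde) | C=O | starting material
28 | 16-methylidene analogue of the target (C16=C17) | C=C1C(=O)[C@]23C[C@H]1C[C@@H](O)[C@H]2[C@@]1(CCC[C@@]2(C)COC(=O)[C@H]21)COC3=O | intermediate
29 | guidongnin C | C[C@H]1C(=O)[C@]23C[C@H]1C[C@@H](O)[C@H]2[C@@]1(CCC[C@@]2(C)COC(=O)[C@H]21)COC3=O | target

## Step count and risks

Total steps: 13. Longest linear sequence: 13 (fully linear from 1).

**Step 8 (the proposed new step).** The acyl radical may fail to add at the neopentyl C9 or add with poor facial control. Fallback with known chemistry, from 20 back to 23: 1-chloro-4-nitrobutane F1 is made from 1-bromo-4-chlorobutane and NaNO2 in DMF. Its nitronate (1,8-diazabicyclo[5.4.0]undec-7-ene, MeCN) undergoes Michael addition to 20, anti to C5, to give the open nitro chloride F2. K2CO3/NaI closes ring C by C-alkylation to the nitro cyclohexane F3. An ozonolytic Nef reaction of its potassium nitronate (KN(SiMe3)2, −78 °C; O3) then gives 23.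

**Step 4.** The acidic β-keto lactone may be enolised instead of methylenated, or 11 may isomerise into conjugation. Fallback from 9 back to 11: NaH and PhNTf2 give the enol triflate F4. Stille coupling with Me4Sn (Pd(PPh3)4, zerovalent palladium, LiCl) gives the 10-methyl unsaturated lactone F5. γ-Deprotonation at C20 (syn to the carbonyl) with LiN(i-Pr)2/HMPA at −78 °C and kinetic α-protonation with AcOH deconjugate F5 to 11.

**Step 11.** Hydride may arrive on the exo face and give the axial alcohol. Fallback from 25 back to 26: reduce deliberately from the exo face with Li[B(sec-Bu)3H] to the axial 11-epi alcohol F6. Invert by Mitsunobu reaction (4-nitrobenzoic acid, PPh3, diisopropyl azodicarboxylate) to the equatorial 4-nitrobenzoate F7. Mild methanolysis (K2CO3, MeOH, 0 °C) then gives 26.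

## Further compounds

F1 | step 8 | 1-chloro-4-nitrobutane | [O-][N+](=O)CCCCCl
F2 | step 8 | open nitro chloride: 9-(4-chloro-1-nitrobutyl)-8-acetyl spirolactone (C9 as in 22; C8 and C11 epimers) | ClCCCC([N+](=O)[O-])[C@@H]1C(C(C)=O)C(=O)OC[C@]12CCC[C@@]3(C)COC(=O)[C@H]32
F3 | step 8 | nitro cyclohexane: 23 with CH–NO2 at C11 in place of the ketone (C11 epimers) | CC(=O)[C@]12CCCC([N+](=O)[O-])[C@H]1[C@@]1(CCC[C@@]3(C)COC(=O)[C@H]31)COC2=O
F4 | step 4 | enol triflate of 9 (C5=C10; OTf on C10) | O=C1OC[C@]2(C)CCCC(OS(=O)(=O)C(F)(F)F)=C12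
F5 | step 4 | 10-methyl unsaturated lactone (R)-3a,7-dimethyl-3a,4,5,6-tetrahydro-2-benzofuran-1(3H)-one | O=C1OC[C@]2(C)CCCC(C)=C12
F6 | step 11 | 11-epi alcohol (axial OH; cis to H-9) | C1C(=O)[C@]23C[C@H]1C[C@H](O)[C@H]2[C@@]1(CCC[C@@]2(C)COC(=O)[C@H]21)COC3=O
F7 | step 11 | 4-nitrobenzoate of 26 (equatorial ester at C11) | C1C(=O)[C@]23C[C@H]1C[C@@H](OC(=O)c4ccc(cc4)[N+](=O)[O-])[C@H]2[C@@]1(CCC[C@@]2(C)COC(=O)[C@H]21)COC3=O
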